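**Retrosynthetic overview**
1. Eurycomalin A 9 ⇐ di-tert-butyl ester 8 (ester cleavage) ⇐ bis-carbinol 7 (two dehydrations give the isopropenyl groups).
2. 7 ⇐ 2 × monomer 6: the C7–C7' biaryl bond is made by anodic dehydrogenative homocoupling of the finished, enantiopure monomer.
3. 6 ⇐ hydroxy ester 4: dihydrofuran ring by intramolecular SNAr (aryl C–O bond, C2–O untouched), then two MeMgBr on the C2 ester.
4. 4 ⇐ aryl Grignard from 1 + methyl (S)-glycidate 2 (Ar–CH2 bond); each (S) centre of the target is the bought glycidate carbon.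
5. Ring order: benzene rings bought, one dihydrofuran ring closed on each monomer, biaryl bond formed last among the skeletal bonds.

Assumption: 1 and 2 are taken as catalogue compounds (2 is the serine-derived (S)-glycidate), and a one-pot operation without isolation counts as one step.

**Step 1**
Reactants: 1 tert-butyl 3-bromo-4-fluorobenzoate; 2 methyl (2S)-oxirane-2-carboxylate
Product: 4 tert-butyl 4-fluoro-3-[(2S)-2-hydroxy-3-methoxy-3-oxopropyl]benzoate, via arylmagnesium chloride 3 (not isolated)
Conditions: 1 (1.2 equiv), i-PrMgCl·LiCl (1.25 equiv), THF, −20 °C, 1 h; then CuI (10 mol %), 2 (1.0 equiv), −40 → −20 °C; aq. NH4Cl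
Reagents that add atoms: i-PrMgCl·LiCl, CC(C)[Mg]Cl.[Li+].[Cl-] (its MgCl sits in 3 only; no atom of it remains in 4)
Why: Turbo-Grignard Br/Mg exchange (helped by the ortho fluorine, tolerated by the tert-butyl ester) followed by CuI-catalysed epoxide opening at the unsubstituted C3 of the glycidate forms the Ar–CH2 bond without touching the C2–O bond, so the bought centre stays (S) and no new stereocentre is made.

**Step 2**
Reactants: 4 tert-butyl 4-fluoro-3-[(2S)-2-hydroxy-3-methoxy-3-oxopropyl]benzoate
Product: 6 tert-butyl (2S)-2-(2-hydroxypropan-2-yl)-2,3-dihydro-1-benzofuran-5-carboxylate, via diester 5 (not isolated)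
Conditions: KN(SiMe3)2 (1.0 equiv), THF/DMPU (10:1), −40 → 0 °C, 1 h; then MeMgBr (3.2 equiv), −78 → −20 °C; aq. NH4Cl
Reagents that add atoms: methylmagnesium bromide MeMgBr, C[Mg]Br
Why: Intramolecular SNAr of the alkoxide on the fluoride para to the ester closes the dihydrofuran ring with C2–O intact, and immediate double Grignard addition to the activated α-aryloxy methyl ester (far faster than attack on the aryl tert-butyl ester) removes the only enolisable C2–H ester before it can epimerise, so C2 stays (S).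

**Step 3**
Reactants: 6 tert-butyl (2S)-2-(2-hydroxypropan-2-yl)-2,3-dihydro-1-benzofuran-5-carboxylate (2 molecules)
Product: 7 di-tert-butyl (2S,2'S)-2,2'-bis(2-hydroxypropan-2-yl)-2,2',3,3'-tetrahydro-7,7'-bi-1-benzofuran-5,5'-dicarboxylate
Conditions: undivided cell, boron-doped diamond anode, graphite cathode, Bu4NPF6 (0.1 M), HFIP, 5 mA cm−2, 1.1 F mol−1, 20 °C, stopped near 70 % conversion (6 recovered)
Reagents that add atoms: none
Why: Proposed new method: anodic dehydrogenative C7–H/C7'–H aryl–aryl homocoupling of an ester-deactivated 2,3-dihydrobenzofuran — one-electron oxidation of 6 (estimated near +2.0 V vs SCE, the carbinol and ester being inert there) gives an HFIP-stabilised arene radical cation, a second molecule of 6 attacks through C7 (the only free position ortho or para to the ring oxygen), and loss of a second electron and two protons gives the biaryl while the cathode evolves H2, with no stereocentre involved and a freely rotating axis; the closest known reaction type is the anodic ortho–ortho dehydrogenative homocoupling of para-substituted phenols and aryl alkyl ethers in HFIP, which has not been shown for acceptor-substituted dihydrobenzofurans carrying a free tertiary alcohol.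

**Step 4**
Reactants: 7 di-tert-butyl (2S,2'S)-2,2'-bis(2-hydroxypropan-2-yl)-2,2',3,3'-tetrahydro-7,7'-bi-1-benzofuran-5,5'-dicarboxylate
Product: 8 di-tert-butyl (2S,2'S)-2,2'-di(prop-1-en-2-yl)-2,2',3,3'-tetrahydro-7,7'-bi-1-benzofuran-5,5'-dicarboxylate
Conditions: Burgess reagent (MeO2C–N(−)–SO2–N(+)Et3, 3 equiv), toluene, 50 °C
Reagents that add atoms: none
Why: Burgess dehydration (syn elimination of the sulfamate ester) of each tertiary carbinol takes a methyl hydrogen, not the oxygen-deactivated C2–H, as in the classical carbinol-to-isopropenyl conversions of 2-(hydroxyisopropyl)dihydrobenzofurans, and leaves both (S) centres untouched.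

**Step 5**
Reactants: 8 di-tert-butyl (2S,2'S)-2,2'-di(prop-1-en-2-yl)-2,2',3,3'-tetrahydro-7,7'-bi-1-benzofuran-5,5'-dicarboxylate
Product: 9 Eurycomalin A, (2S,2'S)-2,2'-di(prop-1-en-2-yl)-2,2',3,3'-tetrahydro-7,7'-bi-1-benzofuran-5,5'-dicarboxylic acid
Conditions: KOH (powdered, 10 equiv), THF, rt; then 1 M HCl to pH 3, 0 °C
Reagents that add atoms: none
Why: Hydroxide cleavage of tert-butyl benzoates (BAC2 acyl substitution) frees both acids under non-acidic conditions, so the acid-sensitive isopropenyl allylic ethers and both (S) centres survive.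

**Compound list**
1 | tert-butyl 3-bromo-4-fluorobenzoate | CC(C)(C)OC(=O)c1ccc(F)c(Br)c1 | starting material
2 | methyl (2S)-oxirane-2-carboxylate (methyl (S)-glycidate) | COC(=O)[C@@H]1CO1 | starting material
3 | [5-(tert-butoxycarbonyl)-2-fluorophenyl]magnesium chloride (LiCl complex) | CC(C)(C)OC(=O)c1ccc(F)c([Mg]Cl)c1 | intermediate
4 | tert-butyl 4-fluoro-3-[(2S)-2-hydroxy-3-methoxy-3-oxopropyl]benzoate | COC(=O)[C@@H](O)Cc1cc(C(=O)OC(C)(C)C)ccc1F | intermediate
5 | 5-tert-butyl 2-methyl (2S)-2,3-dihydro-1-benzofuran-2,5-dicarboxylate | COC(=O)[C@@H]1Cc2cc(C(=O)OC(C)(C)C)ccc2O1 | intermediate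
6 | tert-butyl (2S)-2-(2-hydroxypropan-2-yl)-2,3-dihydro-1-benzofuran-5-carboxylate | CC(C)(O)[C@@H]1Cc2cc(C(=O)OC(C)(C)C)ccc2O1 | intermediate
7 | di-tert-butyl (2S,2'S)-2,2'-bis(2-hydroxypropan-2-yl)-2,2',3,3'-tetrahydro-7,7'-bi-1-benzofuran-5,5'-dicarboxylate | CC(C)(O)[C@@H]1Cc2cc(C(=O)OC(C)(C)C)cc(-c3cc(C(=O)OC(C)(C)C)cc4c3O[C@H](C(C)(C)O)C4)c2O1 | intermediate
8 | di-tert-butyl (2S,2'S)-2,2'-di(prop-1-en-2-yl)-2,2',3,3'-tetrahydro-7,7'-bi-1-benzofuran-5,5'-dicarboxylate | C=C(C)[C@@H]1Cc2cc(C(=O)OC(C)(C)C)cc(-c3cc(C(=O)OC(C)(C)C)cc4c3O[C@H](C(=C)C)C4)c2O1 | intermediate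
9 | Eurycomalin A, (2S,2'S)-2,2'-di(prop-1-en-2-yl)-2,2',3,3'-tetrahydro-7,7'-bi-1-benzofuran-5,5'-dicarboxylic acid | C=C(C)[C@@H]1Cc2cc(C(=O)O)cc(-c3cc(C(=O)O)cc4c3O[C@H](C(=C)C)C4)c2O1 | target

**Totals**
Total step count: 5. Longest linear sequence: 5 (two molecules of 6 are joined in Step 3).

**Steps most likely to fail**

Step 3 (the proposed new anodic homocoupling). Possible failures are dehydrogenation of the dihydrofuran to a benzofuran, loss of the carbinol side chain from the radical cation, or over-oxidation. The fallback uses known chemistry, sets out from 5 (isolated by quenching Step 2 with AcOH before MeMgBr is added) and comes back at 7. Bromination ortho to the ring oxygen (NBS, HFIP, rt) gives 5-tert-butyl 2-methyl (2S)-7-bromo-2,3-dihydro-1-benzofuran-2,5-dicarboxylate F1. The established Ni-catalysed electroreductive homocoupling of aryl bromides (NiBr2(bpy) 10 mol %, Bu4NBr, DMF, sacrificial zinc anode, nickel-foam cathode, constant current, rt; zerovalent nickel is formed at the cathode) then gives 5,5'-di-tert-butyl 2,2'-dimethyl (2S,2'S)-2,2',3,3'-tetrahydro-7,7'-bi-1-benzofuran-2,2',5,5'-tetracarboxylate F2. MeMgBr (4.6 equiv, THF, −78 → −20 °C) converts both methyl esters and gives 7.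

Step 2 (SNAr with an enolisable α-aryloxy ester). Possible failures are partial epimerisation of 5 at C2 by alkoxide or a sluggish ring closure. The fallback sets out from 4 and comes back at 5, which is then taken through the MeMgBr half of Step 2. LiOH (1.05 equiv, THF/H2O, 0 °C) cleaves only the methyl ester to (2S)-3-[5-(tert-butoxycarbonyl)-2-fluorophenyl]-2-hydroxypropanoic acid F3. NaH (2.2 equiv, THF/DMPU, 0 °C → rt) cyclises the alkoxide–carboxylate dianion by SNAr, where the α-C–H of a carboxylate cannot be removed, to (2S)-5-(tert-butoxycarbonyl)-2,3-dihydro-1-benzofuran-2-carboxylic acid F4. TMSCHN2 (toluene/MeOH, 0 °C) re-forms the methyl ester 5.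

Step 4 (double dehydration on the dimer). Possible failures are incomplete bis-elimination, enol-ether isomers or ring-expanded by-products, which are hard to separate on a two-site substrate. The fallback sets out from 6 and comes back at 8, moving the elimination to the monomer and the dimerisation to a reductive coupling that tolerates the alkene. NBS (HFIP, rt) gives tert-butyl (2S)-7-bromo-2-(2-hydroxypropan-2-yl)-2,3-dihydro-1-benzofuran-5-carboxylate F5. Burgess dehydration (toluene, 50 °C) of the single carbinol, with isomers removed on AgNO3-impregnated silica, gives tert-butyl (2S)-7-bromo-2-(prop-1-en-2-yl)-2,3-dihydro-1-benzofuran-5-carboxylate F6. Ni-catalysed electroreductive homocoupling (NiBr2(bpy), Bu4NBr, DMF, zinc anode, rt) gives 8.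

**Further compounds**
F1 | step 3 | 5-tert-butyl 2-methyl (2S)-7-bromo-2,3-dihydro-1-benzofuran-2,5-dicarboxylate | COC(=O)[C@@H]1Cc2cc(C(=O)OC(C)(C)C)cc(Br)c2O1
F2 | step 3 | 5,5'-di-tert-butyl 2,2'-dimethyl (2S,2'S)-2,2',3,3'-tetrahydro-7,7'-bi-1-benzofuran-2,2',5,5'-tetracarboxylate | COC(=O)[C@@H]1Cc2cc(C(=O)OC(C)(C)C)cc(-c3cc(C(=O)OC(C)(C)C)cc4c3O[C@H](C(=O)OC)C4)c2O1
F3 | step 2 | (2S)-3-[5-(tert-butoxycarbonyl)-2-fluorophenyl]-2-hydroxypropanoic acid | OC(=O)[C@@H](O)Cc1cc(C(=O)OC(C)(C)C)ccc1F
F4 | step 2 | (2S)-5-(tert-butoxycarbonyl)-2,3-dihydro-1-benzofuran-2-carboxylic acid | OC(=O)[C@@H]1Cc2cc(C(=O)OC(C)(C)C)ccc2O1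
F5 | step 4 | tert-butyl (2S)-7-bromo-2-(2-hydroxypropan-2-yl)-2,3-dihydro-1-benzofuran-5-carboxylate | CC(C)(O)[C@@H]1Cc2cc(C(=O)OC(C)(C)C)cc(Br)c2O1
F6 | step 4 | tert-butyl (2S)-7-bromo-2-(prop-1-en-2-yl)-2,3-dihydro-1-benzofuran-5-carboxylate | C=C(C)[C@@H]1Cc2cc(C(=O)OC(C)(C)C)cc(Br)c2O1
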